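**Retrosynthetic overview**
- Ring C is closed last: the isoflavone comes from a 2-hydroxydeoxybenzoin and a one-carbon formamide acetal (bonds O1–C2 and C2–C3), then a benzyl ether on ring B is hydrogenolysed.
- The deoxybenzoin comes from a 2-(2-aryl-1-silyloxyethyl)-3,4,5-trimethoxyphenol by desilylation and phenol-assisted dehydrogenation of the carbinol.
- The strategy rests on ring A, which is substituted on five of its six carbons (OMe on C5, C6 and C7, the pyranone oxygen on C8a, the carbonyl carbon on C4a, hydrogen only on C8). This is the pattern of a 2-alkyl-3,4,5-trialkoxyphenol, so ring A is built de novo by benzannulation of the vinylketene from 2,3-dimethoxycyclobut-2-en-1-one (C6, C7, C8, C8a) with a methyl ynol ether (C5, C4a), forming C4a–C8a, C5–C6 and C8–C8a.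
- The cyclobutenone comes from dimethyl squarate (hydride reduction, acetylation, SmI2 deoxygenation). The ynol ether comes from 2,3-dihydroxybenzaldehyde (benzylation, methylation, homologation to the arylacetaldehyde, addition of lithium methoxyacetylide made from chloroacetaldehyde dimethyl acetal, silylation).
- Order of rings: ring B is bought, ring A is formed in step 10, ring C in step 13.

Key step: step 10

Remark on the chemistry: the target is achiral; the carbinol stereocentre of the intermediates is carried as a racemate and is erased by the oxidation in step 12. Atom labels C2–C8a refer to the chromen-4-one numbering of the target.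

**Route**

Step 1
Reactants: 1 dimethyl squarate (3,4-dimethoxycyclobut-3-ene-1,2-dione)
Product: 2 rac-4-hydroxy-2,3-dimethoxycyclobut-2-en-1-one
Conditions: LiAlH(OtBu)3 (1.05 equiv), THF, −78 → 0 °C; Na2SO4·10H2O quench, no acid
Reagents that add atoms: none
Why: Selective 1,2-hydride reduction of one of the two equivalent squarate carbonyls by the mild, bulky aluminium hydride is an established entry to 4-hydroxycyclobutenones, the remaining carbonyl being a deactivated vinylogous ester, and the new C4 carbinol centre forms as a racemate, which is acceptable because it is removed in step 3.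

Step 2
Reactants: 2 rac-4-hydroxy-2,3-dimethoxycyclobut-2-en-1-one
Product: 3 rac-2,3-dimethoxy-4-oxocyclobut-2-en-1-yl acetate
Conditions: Ac2O, Et3N, DMAP (cat.), CH2Cl2, 0 °C
Reagents that add atoms: acetic anhydride, CC(=O)OC(C)=O
Why: DMAP-catalysed O-acylation of a secondary alcohol under basic conditions avoids the acid-induced ionisation of the hydroxycyclobutenone to a cyclobutenedione and installs the leaving group needed for reductive cleavage.

Step 3
Reactants: 3 rac-2,3-dimethoxy-4-oxocyclobut-2-en-1-yl acetate
Product: 4 2,3-dimethoxycyclobut-2-en-1-one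
Conditions: SmI2 (2.2 equiv), THF–MeOH, −78 °C
Reagents that add atoms: none
Why: Reductive cleavage of an α-acyloxy ketone by SmI2 (two single-electron transfers, loss of acetate, protonation of the samarium enolate by methanol) should place hydrogen on the unsubstituted C4 in preference to the methoxy-bearing C2, since this keeps the tetrasubstituted push–pull enol ether, and the low temperature protects the thermally labile cyclobutenone.

Step 4
Reactants: 5 2,3-dihydroxybenzaldehyde
Product: 6 3-(benzyloxy)-2-hydroxybenzaldehyde
Conditions: NaH (2.2 equiv), DMSO, rt; then BnBr (1.0 equiv), rt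
Reagents that add atoms: benzyl bromide, BrCc1ccccc1
Why: Williamson etherification of the dianion is regioselective because the 2-phenoxide is conjugated with and chelated to the formyl group, so the more nucleophilic 3-phenoxide takes up the single equivalent of benzyl bromide.

Step 5
Reactants: 6 3-(benzyloxy)-2-hydroxybenzaldehyde
Product: 7 3-(benzyloxy)-2-methoxybenzaldehyde
Conditions: MeI, K2CO3, DMF, rt
Reagents that add atoms: iodomethane, CI
Why: Williamson O-methylation of the remaining phenol under carbonate conditions is standard and leaves the aldehyde and the benzyl ether untouched.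

Step 6
Reactants: 7 3-(benzyloxy)-2-methoxybenzaldehyde
Product: 8 1-(benzyloxy)-2-methoxy-3-(2-methoxyethenyl)benzene (E/Z mixture)
Conditions: Ph3P(CH2OMe)Cl, KOtBu, THF, 0 °C → rt
Reagents that add atoms: (methoxymethyl)triphenylphosphonium chloride, COC[P+](c1ccccc1)(c1ccccc1)c1ccccc1.[Cl-]
Why: Wittig olefination of a non-enolisable aromatic aldehyde with (methoxymethylidene)triphenylphosphorane should give the enol ether as an E/Z mixture, both isomers leading to the same aldehyde on hydrolysis.

Step 7
Reactants: 8 1-(benzyloxy)-2-methoxy-3-(2-methoxyethenyl)benzene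
Product: 9 (3-benzyloxy-2-methoxyphenyl)acetaldehyde
Conditions: 2 M aq. HCl, THF, 45 °C; used promptly
Reagents that add atoms: water, O
Why: Acid-catalysed enol ether hydrolysis (C-protonation, hydration of the oxocarbenium ion, loss of methanol) releases the one-carbon homologated aldehyde while the aryl methyl and benzyl ethers are stable to dilute acid.

Step 8
Reactants: 9 (3-benzyloxy-2-methoxyphenyl)acetaldehyde; 10 chloroacetaldehyde dimethyl acetal (2-chloro-1,1-dimethoxyethane)
Product: 12 rac-1-(3-benzyloxy-2-methoxyphenyl)-4-methoxybut-3-yn-2-ol, via lithium methoxyacetylide 11 (not isolated)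
Conditions: Et2NH, n-BuLi (3.0 equiv each), THF, 0 °C, then 10 (forms 11); then 9, −78 °C; aq. NaHCO3 work-up, no acid
Reagents that add atoms: none
Why: Twofold elimination and deprotonation of the chloroacetal by lithium diethylamide gives lithium methoxyacetylide, whose 1,2-addition to the aldehyde at −78 °C should outrun enolisation, and the carbinol centre forms as a racemate, which is acceptable because it is oxidised away in step 12.

Step 9
Reactants: 12 rac-1-(3-benzyloxy-2-methoxyphenyl)-4-methoxybut-3-yn-2-ol
Product: 13 rac-tert-butyl{[1-(3-benzyloxy-2-methoxyphenyl)-4-methoxybut-3-yn-2-yl]oxy}dimethylsilane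
Conditions: TBSCl, imidazole, DMF, 0 °C → rt
Reagents that add atoms: tert-butyldimethylsilyl chloride, CC(C)(C)[Si](C)(C)Cl
Why: Imidazole-mediated silylation of a secondary propargylic alcohol proceeds under non-acidic conditions, which protects the ynol ether from Meyer–Schuster rearrangement and masks the carbinol for the thermal step.

Step 10
Reactants: 13 rac-tert-butyl{[1-(3-benzyloxy-2-methoxyphenyl)-4-methoxybut-3-yn-2-yl]oxy}dimethylsilane; 4 2,3-dimethoxycyclobut-2-en-1-one
Product: 18 rac-2-[2-(3-benzyloxy-2-methoxyphenyl)-1-(tert-butyldimethylsilyloxy)ethyl]-3,4,5-trimethoxyphenol, via vinylketene 14 (not isolated), via vinylcyclobutenone adduct 15 (not isolated), via dienylketene 16 (not isolated), via cyclohexadienone 17 (not isolated)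
Conditions: 4 (1.5 equiv), toluene, 110 °C, sealed tube; then K2CO3, MeOH, rt
Reagents that add atoms: none
Why: Danheiser benzannulation: heating opens 4 by 4π electrocyclic cleavage to vinylketene 14, which adds the ynol ether in a [2+2] cycloaddition to give 15, forming C4a–C8a between the chain-bearing alkyne carbon and the ketene carbonyl carbon and C5–C6 between the methoxy-bearing alkyne carbon and the ketene α-carbon. 4π opening of 15 to dienylketene 16, thermal disrotatory 6π electrocyclisation forming C8–C8a (this closes ring A as a six-membered carbocycle, 17) and tautomerisation should then deliver phenol 18. The closest known reaction type is the thermal benzannulation of cyclobutenones with alkoxyalkynes to 2-substituted 3-alkoxyphenols. No stereocentre is created in 18, since the carbinol centre is carried through unchanged as a racemate and the quaternary centre of 15 is lost on ring opening. The step needs the regiochemistry of the [2+2] addition, which is secured by the polarisation of the ynol ether (the carbon β to oxygen is nucleophilic and attacks the electrophilic ketene carbon, so the side chain ends up ortho and the alkyne methoxy meta to the new hydroxyl), and it needs inward rotation of the vinyl group when 15 opens, which is favoured because the methoxy donor on the same carbon rotates outward. A methyl ynol ether has no β-hydrogen and so cannot fragment by retro-ene loss of an alkene at this temperature.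

Step 11
Reactants: 18 rac-2-[2-(3-benzyloxy-2-methoxyphenyl)-1-(tert-butyldimethylsilyloxy)ethyl]-3,4,5-trimethoxyphenol
Product: 19 rac-2-[2-(3-benzyloxy-2-methoxyphenyl)-1-hydroxyethyl]-3,4,5-trimethoxyphenol
Conditions: Bu4NF/AcOH, THF, 0 °C → rt; neutral work-up
Reagents that add atoms: none
Why: Fluoride-induced cleavage of the Si–O bond, buffered with acetic acid, should free the carbinol without generating a phenoxide or ionising the electron-rich benzylic position.

Step 12
Reactants: 19 rac-2-[2-(3-benzyloxy-2-methoxyphenyl)-1-hydroxyethyl]-3,4,5-trimethoxyphenol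
Product: 20 2-(3-benzyloxy-2-methoxyphenyl)-1-(2-hydroxy-4,5,6-trimethoxyphenyl)ethan-1-one
Conditions: DDQ (1.05 equiv), 1,4-dioxane, rt
Reagents that add atoms: none
Why: DDQ dehydrogenation of an ortho-hydroxybenzylic alcohol is strongly accelerated by the free phenol (hydride abstraction through a quinone methide-type pathway), so the carbinol should be converted into the hydrogen-bonded, deactivated 2-hydroxyaryl ketone without touching the benzyl ether, and the stereocentre is removed here.

Step 13
Reactants: 20 2-(3-benzyloxy-2-methoxyphenyl)-1-(2-hydroxy-4,5,6-trimethoxyphenyl)ethan-1-one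
Product: 22 3-(3-benzyloxy-2-methoxyphenyl)-5,6,7-trimethoxy-4H-chromen-4-one, via enaminone 21 (not isolated)
Conditions: Me2NCH(OMe)2 (3 equiv), toluene, 90 °C
Reagents that add atoms: N,N-dimethylformamide dimethyl acetal, COC(OC)N(C)C
Why: Condensation of the doubly activated methylene with the formamide acetal gives enaminone 21, and intramolecular addition–elimination by the ortho-phenol with loss of dimethylamine closes the pyranone ring C, the standard deoxybenzoin route to isoflavones.

Step 14
Reactants: 22 3-(3-benzyloxy-2-methoxyphenyl)-5,6,7-trimethoxy-4H-chromen-4-one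
Product: 23 3-(3-hydroxy-2-methoxyphenyl)-5,6,7-trimethoxy-4H-chromen-4-one (CNP0105642.0)
Conditions: H2 (1 atm), 10% Pd/C, EtOAc–MeOH, rt; stopped at one equivalent of H2
Reagents that add atoms: none
Why: Catalytic hydrogenolysis of the benzylic C–O bond of an aryl benzyl ether at ambient pressure is faster than reduction of the chromone C2–C3 double bond and should free the 3'-phenol.

**Compound list**
1 | dimethyl squarate (3,4-dimethoxycyclobut-3-ene-1,2-dione) | COC1=C(OC)C(=O)C1=O | starting material
2 | rac-4-hydroxy-2,3-dimethoxycyclobut-2-en-1-one | COC1=C(OC)C(=O)C1O | intermediate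
3 | rac-2,3-dimethoxy-4-oxocyclobut-2-en-1-yl acetate | COC1=C(OC)C(=O)C1OC(C)=O | intermediate
4 | 2,3-dimethoxycyclobut-2-en-1-one | COC1=C(OC)C(=O)C1 | intermediate
5 | 2,3-dihydroxybenzaldehyde | O=Cc1cccc(O)c1O | starting material
6 | 3-(benzyloxy)-2-hydroxybenzaldehyde | O=Cc1cccc(OCc2ccccc2)c1O | intermediate
7 | 3-(benzyloxy)-2-methoxybenzaldehyde | O=Cc1cccc(OCc2ccccc2)c1OC | intermediate
8 | 1-(benzyloxy)-2-methoxy-3-(2-methoxyethenyl)benzene (E/Z mixture) | COC=Cc1cccc(OCc2ccccc2)c1OC | intermediate
9 | (3-benzyloxy-2-methoxyphenyl)acetaldehyde | O=CCc1cccc(OCc2ccccc2)c1OC | intermediate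
10 | chloroacetaldehyde dimethyl acetal (2-chloro-1,1-dimethoxyethane) | COC(CCl)OC | starting material
11 | lithium methoxyacetylide (not isolated) | [Li]C#COC | intermediate
12 | rac-1-(3-benzyloxy-2-methoxyphenyl)-4-methoxybut-3-yn-2-ol | COC#CC(O)Cc1cccc(OCc2ccccc2)c1OC | intermediate
13 | rac-tert-butyl{[1-(3-benzyloxy-2-methoxyphenyl)-4-methoxybut-3-yn-2-yl]oxy}dimethylsilane | COC#CC(O[Si](C)(C)C(C)(C)C)Cc1cccc(OCc2ccccc2)c1OC | intermediate
14 | 2,3-dimethoxybuta-1,3-dien-1-one (vinylketene, not isolated) | O=C=C(OC)C(OC)=C | intermediate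
15 | 2-[2-(3-benzyloxy-2-methoxyphenyl)-1-(tert-butyldimethylsilyloxy)ethyl]-3,4-dimethoxy-4-(1-methoxyethenyl)cyclobut-2-en-1-one (racemic diastereomer mixture, not isolated) | O=C1C(C(O[Si](C)(C)C(C)(C)C)Cc2cccc(OCc3ccccc3)c2OC)=C(OC)C1(OC)C(OC)=C | intermediate
16 | (3Z)-2-[2-(3-benzyloxy-2-methoxyphenyl)-1-(tert-butyldimethylsilyloxy)ethyl]-3,4,5-trimethoxyhexa-1,3,5-trien-1-one (racemic, not isolated) | O=C=C(C(O[Si](C)(C)C(C)(C)C)Cc1cccc(OCc2ccccc2)c1OC)/C(OC)=C(OC)\C(OC)=C | intermediate
17 | 2-[2-(3-benzyloxy-2-methoxyphenyl)-1-(tert-butyldimethylsilyloxy)ethyl]-3,4,5-trimethoxycyclohexa-2,4-dien-1-one (racemic, not isolated) | O=C1CC(OC)=C(OC)C(OC)=C1C(O[Si](C)(C)C(C)(C)C)Cc1cccc(OCc2ccccc2)c1OC | intermediate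
18 | rac-2-[2-(3-benzyloxy-2-methoxyphenyl)-1-(tert-butyldimethylsilyloxy)ethyl]-3,4,5-trimethoxyphenol | COc1cc(O)c(C(O[Si](C)(C)C(C)(C)C)Cc2cccc(OCc3ccccc3)c2OC)c(OC)c1OC | intermediate
19 | rac-2-[2-(3-benzyloxy-2-methoxyphenyl)-1-hydroxyethyl]-3,4,5-trimethoxyphenol | COc1cc(O)c(C(O)Cc2cccc(OCc3ccccc3)c2OC)c(OC)c1OC | intermediate
20 | 2-(3-benzyloxy-2-methoxyphenyl)-1-(2-hydroxy-4,5,6-trimethoxyphenyl)ethan-1-one | COc1cc(O)c(C(=O)Cc2cccc(OCc3ccccc3)c2OC)c(OC)c1OC | intermediate
21 | 2-(3-benzyloxy-2-methoxyphenyl)-3-(dimethylamino)-1-(2-hydroxy-4,5,6-trimethoxyphenyl)prop-2-en-1-one (not isolated) | CN(C)C=C(c1cccc(OCc2ccccc2)c1OC)C(=O)c1c(O)cc(OC)c(OC)c1OC | intermediate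
22 | 3-(3-benzyloxy-2-methoxyphenyl)-5,6,7-trimethoxy-4H-chromen-4-one | COc1cc2occ(-c3cccc(OCc4ccccc4)c3OC)c(=O)c2c(OC)c1OC | intermediate
23 | 3-(3-hydroxy-2-methoxyphenyl)-5,6,7-trimethoxy-4H-chromen-4-one | COc1cc2occ(-c3cccc(O)c3OC)c(=O)c2c(OC)c1OC | target

**Step count**
Total: 14 steps. Longest linear sequence: 11 steps (steps 4–14, from 2,3-dihydroxybenzaldehyde); steps 1–3 form the second branch, which joins in step 10.

**Steps most likely to fail**

Step 3 (deoxygenation to the cyclobutenone). The delocalised oxocyclobutenyl enolate may be protonated at the methoxy-bearing carbon, which transposes the double bond. The acetate may also ionise or shift to C2 with loss of the methyl group to give a cyclobutenedione, or the intermediate radical may dimerise before the second electron transfer. Fallback: set out from 2 and acylate it with phenyl chlorothionoformate (pyridine, DMAP, CH2Cl2, 0 °C) to give rac-2,3-dimethoxy-4-oxocyclobut-2-en-1-yl O-phenyl carbonothioate F1. A Barton–McCombie deoxygenation (Bu3SnH, Et3B, air, toluene, 0 °C → rt) then passes through the allylic radical, which should take a hydrogen atom from the stannane at its less hindered, unsubstituted terminus. The room-temperature initiation avoids thermal ring opening, and the fallback comes back to the route at 4.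

Step 10 (benzannulation). The [2+2] addition at the branched, silyloxy-bearing alkyne carbon may be slow, so that the vinylketene dimerises. The phenol 18 may lose silanol by thermal 1,4-elimination through an ortho-quinone methide, or be acylated by a second vinylketene; the methanolic K2CO3 treatment is included to cleave such an aryl ester. Fallback: give up the de novo construction of ring A and use a classical acylation. Set out from 9 and oxidise it (NaClO2, NaH2PO4, 2-methyl-2-butene, t-BuOH–H2O) to (3-benzyloxy-2-methoxyphenyl)acetic acid F2. Friedel–Crafts acylation of purchased 3,4,5-trimethoxyphenol F3 with F2 in BF3·OEt2 at 80 °C, where both positions ortho to the hydroxyl are equivalent, should give the deoxybenzoin, and the fallback comes back to the route at 20.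

Step 12 (oxidation beside a free phenol). The electron-rich trimethoxyphenol ring may be oxidised to a quinone in competition with dehydrogenation of the carbinol, and 19 may dehydrate through an ortho-quinone methide before it is oxidised. Fallback: mask the phenol so that phenol and carbinol are never free together. Set out from 18 and alkylate it (allyl bromide, K2CO3, acetone, 50 °C) to rac-{1-[2-(allyloxy)-4,5,6-trimethoxyphenyl]-2-(3-benzyloxy-2-methoxyphenyl)ethoxy}(tert-butyl)dimethylsilane F4. Desilylation (Bu4NF, THF) gives rac-1-[2-(allyloxy)-4,5,6-trimethoxyphenyl]-2-(3-benzyloxy-2-methoxyphenyl)ethan-1-ol F5, and oxidation with Dess–Martin periodinane (NaHCO3, CH2Cl2) gives 1-[2-(allyloxy)-4,5,6-trimethoxyphenyl]-2-(3-benzyloxy-2-methoxyphenyl)ethan-1-one F6. Deallylation with Pd(PPh3)4 (zerovalent palladium) and morpholine in THF then frees the phenol, and the fallback comes back to the route at 20.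

**Further compounds**
F1 | step 3 | rac-2,3-dimethoxy-4-oxocyclobut-2-en-1-yl O-phenyl carbonothioate | COC1=C(OC)C(=O)C1OC(=S)Oc1ccccc1
F2 | step 10 | (3-benzyloxy-2-methoxyphenyl)acetic acid | OC(=O)Cc1cccc(OCc2ccccc2)c1OC
F3 | step 10 | 3,4,5-trimethoxyphenol (purchased) | COc1cc(O)cc(OC)c1OC
F4 | step 12 | rac-{1-[2-(allyloxy)-4,5,6-trimethoxyphenyl]-2-(3-benzyloxy-2-methoxyphenyl)ethoxy}(tert-butyl)dimethylsilane | COc1cc(OCC=C)c(C(O[Si](C)(C)C(C)(C)C)Cc2cccc(OCc3ccccc3)c2OC)c(OC)c1OC
F5 | step 12 | rac-1-[2-(allyloxy)-4,5,6-trimethoxyphenyl]-2-(3-benzyloxy-2-methoxyphenyl)ethan-1-ol | COc1cc(OCC=C)c(C(O)Cc2cccc(OCc3ccccc3)c2OC)c(OC)c1OC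
F6 | step 12 | 1-[2-(allyloxy)-4,5,6-trimethoxyphenyl]-2-(3-benzyloxy-2-methoxyphenyl)ethan-1-one | COc1cc(OCC=C)c(C(=O)Cc2cccc(OCc3ccccc3)c2OC)c(OC)c1OC
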